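**Plan**
- Retrosynthesis: the O1–C2 bond of ring C is cut together with the C3–H bond (retro oxa-Michael/protonation) to an α-aryl vinyl ketone. Then C2 is taken out (retro-Mannich methylenation), the C3–C1′ bond is cut (ketone α-arylation), then the C3′–C1″ aryl–allyl bond, and last the C7″–OH bond (hydration of geranyl acetate).
- Enabling feature: O1 is β to the C4 carbonyl, C2 is an unsubstituted CH2, C3 is an enolizable CH, and ring A is a phloroglucinol whose two hydroxyls ortho to the acyl carbon are equivalent. One oxa-Michael addition onto a C3=C2H2 enone therefore closes ring C without a regiochemical choice and leaves an enol whose protonation creates C3.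
- Forward: side chain (steps 1–4), ring B bromide (5–7), rings A and B joined as a deoxybenzoin (8, 9), enone with ring A masked as acid-labile acetals (10), ring C closed and C3 set in one catalytic operation (11), desilylation (12).
- Stereochemistry: the (E)-alkene comes unchanged from geranyl acetate. C3 (S) comes from catalyst-controlled protonation in step 11 and afterwards meets only buffered fluoride.

Key step: step 11

Remark: compounds with 1-ethoxyethyl groups (14–18, F9) are mixtures of epimers at the acetal carbons, left undefined in the SMILES and lost in step 11; the sense of induction in step 11 is not assigned in advance, and a first run would show which enantiomer of the catalyst to use.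

Abbreviation used in names: ArB = 2,4-bis(tert-butyldimethylsilyloxy)-3-[(2E)-3,7-dimethyl-7-(triethylsilyloxy)oct-2-en-1-yl]phenyl.

Step 1
Reactants: 1 geranyl acetate [(2E)-3,7-dimethylocta-2,6-dien-1-yl acetate]
Product: 3 (2E)-7-hydroxy-3,7-dimethyloct-2-en-1-yl acetate, via organomercurial 2 (not isolated)
Conditions: Hg(OAc)2 (1.05 equiv), THF/H2O 1:1, rt; then NaBH4, 3 M aq NaOH, 0 °C
Reagents that add atoms: water, O
Why: Markovnikov oxymercuration–demercuration should hydrate only the electron-richer 6,7-alkene, because the 2,3-alkene is deactivated by the allylic acetoxy group, and it leaves the (E)-geometry untouched.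

Step 2
Reactants: 3 (2E)-7-hydroxy-3,7-dimethyloct-2-en-1-yl acetate
Product: 4 (2E)-3,7-dimethyl-7-(triethylsilyloxy)oct-2-en-1-yl acetate
Conditions: TESOTf (1.2 equiv), 2,6-lutidine, CH2Cl2, −78 → 0 °C
Reagents that add atoms: triethylsilyl trifluoromethanesulfonate, CC[Si](CC)(CC)OS(=O)(=O)C(F)(F)F
Why: silylation of the hindered tertiary alcohol with a silyl triflate, so that the hydroxyl can neither cyclize onto the allylic bromide of step 4 nor quench the Grignard reagent of step 7.

Step 3
Reactants: 4 (2E)-3,7-dimethyl-7-(triethylsilyloxy)oct-2-en-1-yl acetate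
Product: 5 (2E)-3,7-dimethyl-7-(triethylsilyloxy)oct-2-en-1-ol
Conditions: K2CO3 (0.2 equiv), MeOH, 0 °C → rt
Reagents that add atoms: none
Why: base-catalysed transesterification (methanolysis) of the acetate, to which the tertiary triethylsilyl ether is stable.

Step 4
Reactants: 5 (2E)-3,7-dimethyl-7-(triethylsilyloxy)oct-2-en-1-ol
Product: 7 {[(6E)-8-bromo-2,6-dimethyloct-6-en-2-yl]oxy}triethylsilane, via allylic mesylate 6 (not isolated)
Conditions: MsCl, Et3N, THF, −40 °C; then LiBr in THF, −40 → 0 °C
Reagents that add atoms: lithium bromide, [Li+].[Br-]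
Why: mesylation followed by SN2 displacement with bromide at the primary allylic carbon under non-acidic conditions should keep both the alkene geometry and the silyl ether.

Step 5
Reactants: 8 2-iodobenzene-1,3-diol (2-iodoresorcinol)
Product: 9 4-bromo-2-iodobenzene-1,3-diol
Conditions: NBS (1.0 equiv), MeCN, −30 → 0 °C
Reagents that add atoms: N-bromosuccinimide, O=C1CCC(=O)N1Br
Why: electrophilic aromatic bromination; C4 and C6 are equivalent and each is ortho to one hydroxyl and para to the other, so one equivalent at low temperature should give the monobromide.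

Step 6
Reactants: 9 4-bromo-2-iodobenzene-1,3-diol
Product: 10 1-bromo-2,4-bis(tert-butyldimethylsilyloxy)-3-iodobenzene
Conditions: TBSCl (2.5 equiv), imidazole, DMF, rt
Reagents that add atoms: tert-butyldimethylsilyl chloride, CC(C)(C)[Si](C)(C)Cl
Why: standard silylation of phenols; the aryl silyl ethers should survive base, palladium catalysis and the acid of step 11 and leave at the end with fluoride.

Step 7
Reactants: 10 1-bromo-2,4-bis(tert-butyldimethylsilyloxy)-3-iodobenzene; 7 {[(6E)-8-bromo-2,6-dimethyloct-6-en-2-yl]oxy}triethylsilane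
Product: 12 1-bromo-2,4-bis(tert-butyldimethylsilyloxy)-3-[(2E)-3,7-dimethyl-7-(triethylsilyloxy)oct-2-en-1-yl]benzene (ArB–Br), via arylmagnesium chloride 11 (not isolated)
Conditions: i-PrMgCl·LiCl (1.05 equiv), THF, −20 °C; then Li2CuCl4 (5 mol%), 7 (1.1 equiv), −20 → 0 °C
Reagents that add atoms: none
Why: iodine–magnesium exchange is much faster at the iodide flanked by two oxygens than at the bromide, and the copper-catalysed Grignard–allyl bromide coupling should occur at the unhindered α-carbon (SN2; γ-attack would build a quaternary carbon on a di-ortho-substituted arene) with retention of the (E)-geometry.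

Step 8
Reactants: 13 1-(2,4,6-trihydroxyphenyl)ethan-1-one (2′,4′,6′-trihydroxyacetophenone, dried)
Product: 14 1-[2,4,6-tris(1-ethoxyethoxy)phenyl]ethan-1-one
Conditions: NaH (3.5 equiv), DMF, 0 °C; 1-chloroethyl ethyl ether (3.6 equiv), 0 °C → rt
Reagents that add atoms: 1-chloroethyl ethyl ether, CCOC(C)Cl
Why: O-alkylation of the three phenoxides with an α-chloro ether (as in the making of methoxymethyl ethers) also caps the two chelated ortho hydroxyls, and the resulting acetaldehyde acetals are base-stable yet acid-labile enough for step 11.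

Step 9
Reactants: 14 1-[2,4,6-tris(1-ethoxyethoxy)phenyl]ethan-1-one; 12 ArB–Br
Product: 15 2-ArB-1-[2,4,6-tris(1-ethoxyethoxy)phenyl]ethan-1-one (deoxybenzoin)
Conditions: Pd2(dba)3 (2.5 mol%), XPhos (6 mol%), K3PO4 (2.5 equiv), toluene, 90 °C
Reagents that add atoms: none
Why: palladium-catalysed α-arylation of the methyl ketone enolate (oxidative addition of the aryl bromide to zerovalent palladium, enolate transmetalation, reductive elimination), with a bulky biaryl phosphine for the ortho-substituted electron-rich bromide and a phosphate base that spares the silyl ethers.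

Step 10
Reactants: 15 2-ArB-1-[2,4,6-tris(1-ethoxyethoxy)phenyl]ethan-1-one
Product: 18 2-ArB-1-[2,4,6-tris(1-ethoxyethoxy)phenyl]prop-2-en-1-one, via Mannich base 16 (not isolated), via ammonium iodide 17 (not isolated)
Conditions: LiN(SiMe3)2 (1.1 equiv), THF, −78 °C; Me2N+=CH2 I− (Eschenmoser's salt, 1.3 equiv), −78 °C → rt; then MeI, CH2Cl2, rt; then aq NaHCO3, rt
Reagents that add atoms: N,N-dimethylmethyleneiminium iodide (Eschenmoser's salt), C=[N+](C)C.[I-]
Why: Mannich reaction of the benzylic enolate, N-methylation and E1cB (Hofmann-type) elimination give the α-methylene ketone, which cannot cyclize at this stage because both ortho oxygens of ring A are capped.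

Step 11
Reactants: 18 2-ArB-1-[2,4,6-tris(1-ethoxyethoxy)phenyl]prop-2-en-1-one
Product: 21 (3S)-3-ArB-5,7-dihydroxy-2,3-dihydro-4H-chromen-4-one, via trihydroxyphenyl enone 19 (not isolated), via chromene enol 20 (not isolated)
Conditions: 3,3′-bis(2,4,6-triisopropylphenyl)-1,1′-binaphthyl-2,2′-diyl N-triflylphosphoramide (10 mol%) of the handedness that delivers 21, MeOH (3.3 equiv), toluene, −30 °C
Reagents that add atoms: none
Why: Proposed new method: the chiral acid first passes the three 1-ethoxyethyl groups of 18 on to methanol, so that the chelated 2,4,6-trihydroxyphenyl ketone 19 is set free only in the presence of the catalyst; the acid then activates the C4 carbonyl while one of the two equivalent ortho hydroxyls of ring A adds to the terminal carbon C2 (oxa-Michael addition, 6-endo-trig closure of ring C) to give the achiral enol 20. The only stereocentre, C3, arises in the tautomerization that follows: the catalyst, hydrogen-bonded through P=O to the enol hydroxyl, delivers its N–H proton to one face of C3 inside the pocket of the 3,3′-aryl groups, so the configuration is under catalyst control. The closest known reaction types are the chiral N-triflyl phosphoramide-catalysed Nazarov cyclization that ends in an enantioselective enol protonation, the chiral Brønsted acid-catalysed protonation of silyl enol ethers of 2-aryl cyclic ketones, and the racemic closure of 2-hydroxydeoxybenzoins with formaldehyde and an amine to isoflavanones; the acid-catalysed phenol oxa-Michael addition to an α-aryl vinyl ketone with catalyst-controlled protonation is the new element. The step needs conjugate attack at C2 in place of Markovnikov closure at the α-carbon (which would give a coumaranone) and attack by a ring A oxygen only; carbonyl activation at low temperature should secure the first and the silyl ethers on both ring B oxygens the second. The product must not enolize again, which the low temperature, the absence of base and the hydrogen bond of the new 5-hydroxyl to the ketone should ensure.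

Step 12
Reactants: 21 (3S)-3-ArB-5,7-dihydroxy-2,3-dihydro-4H-chromen-4-one
Product: 22 (3S)-3-{2,4-dihydroxy-3-[(2E)-7-hydroxy-3,7-dimethyloct-2-en-1-yl]phenyl}-5,7-dihydroxy-2,3-dihydro-4H-chromen-4-one (target)
Conditions: HF·pyridine, pyridine, THF, 0 °C → rt
Reagents that add atoms: none
Why: fluoride cleavage of the two aryl silyl ethers and the tertiary silyl ether in a weakly acidic buffered medium should avoid both enolization at C3 and acid-induced addition of the flanking phenols to the side-chain alkene.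

**Compound list**
1 | geranyl acetate, (2E)-3,7-dimethylocta-2,6-dien-1-yl acetate | C/C(=C\COC(C)=O)CCC=C(C)C | starting material
2 | (2E)-6-(acetoxymercurio)-7-hydroxy-3,7-dimethyloct-2-en-1-yl acetate (racemic at C6) | C/C(=C\COC(C)=O)CCC([Hg]OC(C)=O)C(C)(C)O | intermediate
3 | (2E)-7-hydroxy-3,7-dimethyloct-2-en-1-yl acetate | C/C(=C\COC(C)=O)CCCC(C)(C)O | intermediate
4 | (2E)-3,7-dimethyl-7-(triethylsilyloxy)oct-2-en-1-yl acetate | C/C(=C\COC(C)=O)CCCC(C)(C)O[Si](CC)(CC)CC | intermediate
5 | (2E)-3,7-dimethyl-7-(triethylsilyloxy)oct-2-en-1-ol | C/C(=C\CO)CCCC(C)(C)O[Si](CC)(CC)CC | intermediate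
6 | (2E)-3,7-dimethyl-7-(triethylsilyloxy)oct-2-en-1-yl methanesulfonate | C/C(=C\COS(C)(=O)=O)CCCC(C)(C)O[Si](CC)(CC)CC | intermediate
7 | {[(6E)-8-bromo-2,6-dimethyloct-6-en-2-yl]oxy}triethylsilane | C/C(=C\CBr)CCCC(C)(C)O[Si](CC)(CC)CC | intermediate
8 | 2-iodobenzene-1,3-diol | Oc1cccc(O)c1I | starting material
9 | 4-bromo-2-iodobenzene-1,3-diol | Oc1ccc(Br)c(O)c1I | intermediate
10 | 1-bromo-2,4-bis(tert-butyldimethylsilyloxy)-3-iodobenzene | CC(C)(C)[Si](C)(C)Oc1ccc(Br)c(O[Si](C)(C)C(C)(C)C)c1I | intermediate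
11 | [3-bromo-2,6-bis(tert-butyldimethylsilyloxy)phenyl]magnesium chloride | CC(C)(C)[Si](C)(C)Oc1ccc(Br)c(O[Si](C)(C)C(C)(C)C)c1[Mg]Cl | intermediate
12 | 1-bromo-2,4-bis(tert-butyldimethylsilyloxy)-3-[(2E)-3,7-dimethyl-7-(triethylsilyloxy)oct-2-en-1-yl]benzene | C/C(=C\Cc1c(O[Si](C)(C)C(C)(C)C)ccc(Br)c1O[Si](C)(C)C(C)(C)C)CCCC(C)(C)O[Si](CC)(CC)CC | intermediate
13 | 1-(2,4,6-trihydroxyphenyl)ethan-1-one | CC(=O)c1c(O)cc(O)cc1O | starting material
14 | 1-[2,4,6-tris(1-ethoxyethoxy)phenyl]ethan-1-one (acetal epimers) | CCOC(C)Oc1cc(OC(C)OCC)c(C(C)=O)c(OC(C)OCC)c1 | intermediate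
15 | 2-ArB-1-[2,4,6-tris(1-ethoxyethoxy)phenyl]ethan-1-one (acetal epimers) | C/C(=C\Cc1c(O[Si](C)(C)C(C)(C)C)ccc(CC(=O)c2c(OC(C)OCC)cc(OC(C)OCC)cc2OC(C)OCC)c1O[Si](C)(C)C(C)(C)C)CCCC(C)(C)O[Si](CC)(CC)CC | intermediate
16 | 2-ArB-3-(dimethylamino)-1-[2,4,6-tris(1-ethoxyethoxy)phenyl]propan-1-one (racemic, acetal epimers) | C/C(=C\Cc1c(O[Si](C)(C)C(C)(C)C)ccc(C(CN(C)C)C(=O)c2c(OC(C)OCC)cc(OC(C)OCC)cc2OC(C)OCC)c1O[Si](C)(C)C(C)(C)C)CCCC(C)(C)O[Si](CC)(CC)CC | intermediate
17 | {2-ArB-3-oxo-3-[2,4,6-tris(1-ethoxyethoxy)phenyl]propyl}trimethylammonium iodide (racemic, acetal epimers) | C/C(=C\Cc1c(O[Si](C)(C)C(C)(C)C)ccc(C(C[N+](C)(C)C)C(=O)c2c(OC(C)OCC)cc(OC(C)OCC)cc2OC(C)OCC)c1O[Si](C)(C)C(C)(C)C)CCCC(C)(C)O[Si](CC)(CC)CC.[I-] | intermediate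
18 | 2-ArB-1-[2,4,6-tris(1-ethoxyethoxy)phenyl]prop-2-en-1-one (acetal epimers) | C/C(=C\Cc1c(O[Si](C)(C)C(C)(C)C)ccc(C(=C)C(=O)c2c(OC(C)OCC)cc(OC(C)OCC)cc2OC(C)OCC)c1O[Si](C)(C)C(C)(C)C)CCCC(C)(C)O[Si](CC)(CC)CC | intermediate
19 | 2-ArB-1-(2,4,6-trihydroxyphenyl)prop-2-en-1-one | C/C(=C\Cc1c(O[Si](C)(C)C(C)(C)C)ccc(C(=C)C(=O)c2c(O)cc(O)cc2O)c1O[Si](C)(C)C(C)(C)C)CCCC(C)(C)O[Si](CC)(CC)CC | intermediate
20 | 3-ArB-2H-chromene-4,5,7-triol (enol) | C/C(=C\Cc1c(O[Si](C)(C)C(C)(C)C)ccc(C2=C(O)c3c(O)cc(O)cc3OC2)c1O[Si](C)(C)C(C)(C)C)CCCC(C)(C)O[Si](CC)(CC)CC | intermediate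
21 | (3S)-3-ArB-5,7-dihydroxy-2,3-dihydro-4H-chromen-4-one | C/C(=C\Cc1c(O[Si](C)(C)C(C)(C)C)ccc([C@H]2COc3cc(O)cc(O)c3C2=O)c1O[Si](C)(C)C(C)(C)C)CCCC(C)(C)O[Si](CC)(CC)CC | intermediate
22 | (3S)-3-{2,4-dihydroxy-3-[(2E)-7-hydroxy-3,7-dimethyloct-2-en-1-yl]phenyl}-5,7-dihydroxy-2,3-dihydro-4H-chromen-4-one | C/C(=C\Cc1c(O)ccc([C@H]2COc3cc(O)cc(O)c3C2=O)c1O)CCCC(C)(C)O | target

**Totals**
Total step count: 12. Longest linear sequence: 9 steps (1–4, 7, 9–12).

**Steps most likely to fail**

Step 11 (the proposed new method). What may go wrong: proton transfer to enol 20 with poor facial selectivity, re-enolization of 21 under the acid, closure of 19 before the catalyst engages it, or capture of the acetal-derived oxocarbenium ion by ring A. Fallback with known chemistry, setting out from 18: PPTS in MeOH/CH2Cl2 removes the acetals and a little Et3N then closes ring C without stereocontrol to the racemic isoflavanone F1. TBSOTf/2,6-lutidine caps the 5- and 7-hydroxyls to give the racemic pentasilyl ketone F2. Asymmetric transfer hydrogenation with RuCl[(S,S)-TsDPEN](p-cymene) in HCO2H/Et3N, run as a dynamic kinetic resolution (the α-aryl ketone racemizes through its enol while one enantiomer is reduced), should give the cis-(3S,4S)-isoflavan-4-ol F3. Dess–Martin periodinane (NaHCO3, CH2Cl2) oxidizes C4 back without touching C3 to the (3S)-ketone F4. HF·pyridine under the conditions of step 12 removes all five silyl groups, and the sequence comes back to the route at 22.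

Step 7. What may go wrong: slow C–C bond formation at the aryl carbon flanked by two bulky silyloxy groups, so that attack at the γ-carbon, loss of alkene geometry, migration of silicon from oxygen to carbon or homocoupling of 7 compete. Fallback, setting out from 9: MOMCl/i-Pr2NEt gives the bis(methoxymethyl) ether F5. Iodine–lithium exchange with n-BuLi at −78 °C, transmetalation with CuBr·SMe2 and alkylation with 7 (the standard arylcopper route to 2-allylated resorcinol ethers, here with two small chelating acetals next to the metal) give the coupled bis(methoxymethyl) ether F6. HCl in MeOH at 40 °C removes both acetals and the silyl ether to give the triol F7. TBSCl/imidazole silylates the two phenols to give the bis(silyl ether) F8, and TESOTf/2,6-lutidine then silylates the tertiary alcohol, which brings the sequence back to the route at 12.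

Step 9. What may go wrong: slow oxidative addition or reductive elimination at the hindered, electron-rich bromide, so that base-induced loss of aryl silyl ethers, aldol self-condensation of 14 or double arylation take over. Fallback, setting out from 14: LiN(i-Pr)2 then TMSCl gives the silyl enol ether F9, which replaces the alkali enolate by a neutral enolate equivalent. Its coupling with 12 under Pd(OAc)2/P(t-Bu)3 with Bu3SnF in toluene at 80 °C (a tin enolate formed in situ is arylated, with no stoichiometric base present) comes back to the route at 15.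

**Further compounds**
F1 | step 11 | racemic 3-ArB-5,7-dihydroxy-2,3-dihydro-4H-chromen-4-one | C/C(=C\Cc1c(O[Si](C)(C)C(C)(C)C)ccc(C2COc3cc(O)cc(O)c3C2=O)c1O[Si](C)(C)C(C)(C)C)CCCC(C)(C)O[Si](CC)(CC)CC
F2 | step 11 | racemic 3-ArB-5,7-bis(tert-butyldimethylsilyloxy)-2,3-dihydro-4H-chromen-4-one | C/C(=C\Cc1c(O[Si](C)(C)C(C)(C)C)ccc(C2COc3cc(O[Si](C)(C)C(C)(C)C)cc(O[Si](C)(C)C(C)(C)C)c3C2=O)c1O[Si](C)(C)C(C)(C)C)CCCC(C)(C)O[Si](CC)(CC)CC
F3 | step 11 | cis-(3S,4S)-3-ArB-5,7-bis(tert-butyldimethylsilyloxy)-3,4-dihydro-2H-chromen-4-ol | C/C(=C\Cc1c(O[Si](C)(C)C(C)(C)C)ccc([C@H]2COc3cc(O[Si](C)(C)C(C)(C)C)cc(O[Si](C)(C)C(C)(C)C)c3[C@H]2O)c1O[Si](C)(C)C(C)(C)C)CCCC(C)(C)O[Si](CC)(CC)CC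
F4 | step 11 | (3S)-3-ArB-5,7-bis(tert-butyldimethylsilyloxy)-2,3-dihydro-4H-chromen-4-one | C/C(=C\Cc1c(O[Si](C)(C)C(C)(C)C)ccc([C@H]2COc3cc(O[Si](C)(C)C(C)(C)C)cc(O[Si](C)(C)C(C)(C)C)c3C2=O)c1O[Si](C)(C)C(C)(C)C)CCCC(C)(C)O[Si](CC)(CC)CC
F5 | step 7 | 1-bromo-3-iodo-2,4-bis(methoxymethoxy)benzene | COCOc1ccc(Br)c(OCOC)c1I
F6 | step 7 | 1-bromo-3-[(2E)-3,7-dimethyl-7-(triethylsilyloxy)oct-2-en-1-yl]-2,4-bis(methoxymethoxy)benzene | C/C(=C\Cc1c(OCOC)ccc(Br)c1OCOC)CCCC(C)(C)O[Si](CC)(CC)CC
F7 | step 7 | 4-bromo-2-[(2E)-7-hydroxy-3,7-dimethyloct-2-en-1-yl]benzene-1,3-diol | C/C(=C\Cc1c(O)ccc(Br)c1O)CCCC(C)(C)O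
F8 | step 7 | (6E)-8-[3-bromo-2,6-bis(tert-butyldimethylsilyloxy)phenyl]-2,6-dimethyloct-6-en-2-ol | C/C(=C\Cc1c(O[Si](C)(C)C(C)(C)C)ccc(Br)c1O[Si](C)(C)C(C)(C)C)CCCC(C)(C)O
F9 | step 9 | trimethyl({1-[2,4,6-tris(1-ethoxyethoxy)phenyl]ethenyl}oxy)silane (acetal epimers) | CCOC(C)Oc1cc(OC(C)OCC)c(C(=C)O[Si](C)(C)C)c(OC(C)OCC)c1
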